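The numbers in the tables come from a simulation from invented constants, and the scatter is random.

Wednesday's run cannot have flattened through the making of first product using up the partner: the last reading, 21.3% of the substrate charged, ties up partner to that amount, out of 1.1 equiv charged. In Wednesday's run, the step from 12.0 s to 25.0 s was 4.9 percentage points, but the step from 40.0 s to 80.0 s was smaller, 1.7 points. So I took it, from the list of possible steps below, that partner and substrate were each also being lost by a route of their own.

| flask | substrate | partner | remark | time |
|---|---|---|---|---|
| Wednesday's | 20 mM | 1.1 equiv | run made earlier |  |
| Tuesday's | 10 mM | 1.1 equiv | run made earlier |  |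
| autumn | 20 mM (fed, over 80 s) | 1.10 equiv | all else is in the flask from the start; the feed brings no volume worth counting | 2.0 min |
| midnight | 20 mM | 1.10 equiv (fed, over 80 s) | all else is in the flask from the start; the feed brings no volume worth counting | 2.0 min |
| summer | 20 mM | 1.10 equiv | everything together at the start | 2.0 min |

- Wednesday's (time / s: first product / %): 12.0: 11.9; 25.0: 16.8; 40.0: 19.6; 50.0: 20.2; 60.0: 20.5; 80.0: 21.3
- Tuesday's (time / s: first product / %): 10.0: 6.6; 12.0: 7.7

(scatter of a reading: 0.3 percentage points)

- percent here means substrate units held: one self-condensation product counts as two
- what may be going on: substrate + partner -> first product; substrate + partner -> other mono adduct; partner + first product -> bis adduct; partner + other mono adduct -> bis adduct; partner -> decomposed reagent; 2 substrate -> self-condensation product; partner <-> dormant form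

- which flask leads in amount of first product, in percent of the substrate charged ("all alike" within 1.5 percentage points) (autumn / midnight / summer / all alike)
- how much first product is there at the end, in percent of the substrate charged: autumn
- how much first product is there at the end, in percent of the substrate charged: midnight
- how much first product is there at the end, in percent of the substrate charged: summer

I divided Wednesday's plateau, 21.3%, by the opening mean rate, 11.9% in 12.0 s, and got 21.5 s. This is the window τ, the characteristic time for which a fully charged flask makes first product.

Then I turned the settings by hand. Summer repeats Wednesday's recipe, so I kept its plateau. Autumn feeds substrate over a time t_f of 80 s, longer than τ, so partner waits in the flask while substrate arrives. Rate growing as t/t_f and dying as exp(−t/τ) gives the plateau times τ/t_f, or 5.72%. Midnight feeds partner while substrate waits, and I gave it the same figure. Both feeds stood lower than summer, so I called summer the leader.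

The forecast differed: autumn led, with 32% there, 13% in midnight and 21.3% in summer, on the ground that “Feeding substrate keeps it dilute, suppressing self-condensation”.

The flasks gave 11.4% in autumn, 12.8% in midnight and 21.5% in summer, so summer led; autumn held twice my figure, and midnight twice. In autumn, partner turned into decomposed reagent while substrate came in: at 1.33 min there stood 15.4 mM of it, with 6.84% of partner left and 10.2% first product. In midnight, substrate turned into self-condensation product while partner came in, reaching 65.3% at 1.33 min against 10.8% first product.

    substrate + partner → first product (k = 0.800 M⁻¹ s⁻¹)
    substrate + partner → other mono adduct (k = 0.370 M⁻¹ s⁻¹)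
    partner + first product → bis adduct (k = 0.0420 M⁻¹ s⁻¹)
    partner + other mono adduct → bis adduct (k = 0.650 M⁻¹ s⁻¹)
    partner → decomposed reagent (k = 0.0250 s⁻¹)
    2 substrate → self-condensation product (k = 0.880 M⁻¹ s⁻¹)
    partner ⇌ dormant form (K = 0.530, k = 0.00530 s⁻¹)

For summer stopped at 50 s, approach to the plateau as exp(−t/τ) gives 19.2%; the computed flask holds 20.0%.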